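The numbers were chosen freely; the flask was simulated.

Watch L.

D 0.50 mM; Z 0.27 mM (held); X 19 µM; time 5.0 s

    D + L + X → X + G (k1 = 1.0 × 10⁸ L² mol⁻² s⁻¹)
    Z ⇌ L, rate k2*(csat - [L]) (k2 = 0.17 s⁻¹, csat = 0.27 mM)
    D ⇌ E (K3 = 6.5, k3 = 0.023 s⁻¹)
    G → J (k4 = 0.41 s⁻¹)

1. the G standing at 5.0 s, as a percentage of the D charged
2. concentration of L in solution at 5.0 s, in percent of saturation

- at the start none of L is dissolved
- run time (flask): 5.0 s

Minutes of our meeting on this flask, whose reckoning I commit to as my own. The chair proposed counting turnovers of X, since each one takes up a D and an L and leaves a G. She argued that, with D and X as charged, L is used up in a pseudo-first-order way, at 0.950 s⁻¹: the drain constant, the step-one rate constant times D times X. This is faster than the transfer coefficient 0.17 s⁻¹, she said, so L should stay well below saturation while D lasts.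

A colleague added that L approaches the balance of transfer and drain with a half-time of 0.619 s, short against 5.0 s. He therefore put sat at the balance, transfer coefficient over transfer coefficient plus drain constant: 15.2%.

At that balance each X turns over at a frequency of 2.05 s⁻¹. The chair let G form at this pace and decay to J at 0.41 s⁻¹, which gave 16.5%. I minuted the warning that at this pace 0.195 mM of the 0.50 mM of D goes by 5.0 s, so the reckoned y should come out high and sat low.

The forecast stood at 13.4% and 20%, holding that “L stays far below saturation”.

The run gives 13.2% and 20.0%. In this flask D stands at 62.1% of its charge at 5.00 s. That share brings the drain constant down to 0.590 s⁻¹ and moves the balance up to 22.4%, a little above the reading. In the neighbour flask charged with 0.20 mM of D, D stands at 50.3% of its charge at 5.00 s, which makes the drain constant 0.191 s⁻¹ and the balance 47.1%. L in that neighbour flask reads less than this balance, 35.7% of saturation at 5.00 s.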